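**Retrosynthetic overview**
- Feature: in the dioxane ring (O1–C2–C3–O4–C4a–C8a) the C2–O1 bond is benzylic to the 4-oxygenated 3,5-dimethoxyphenyl ring and heterolyses readily. A closure at C2 would endanger the C2 configuration, so O1 is joined last to arene carbon C8a, the fusion carbon next to C8–H and not the OMe-flanked C4a.
- Disconnection 1 (the only ring formed, last skeletal bond): O1–C8a, by intramolecular copper-catalysed Ullmann etherification of a threo-(1R,2R) bromo alcohol. Both benzene rings are bought.
- Disconnection 2: the C2 carbinol comes from Felkin–Anh hydride reduction of an α-aryloxy aryl ketone. The ketone comes from a Weinreb amide and a MOM-protected 4-hydroxy-3,5-dimethoxyphenyl Grignard reagent.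
- Disconnection 3: C3–O4, by Mitsunobu inversion of ethyl (S)-lactate with 6-bromoeugenol. The eugenol OH already sits on the OMe-flanked carbon and the bromine marks C8a, so ring regiochemistry follows from the order of bond formation.
- End game: MOM removal under conditions that leave C2–O1 intact.

Key step: step 7

Remark: benzodioxine numbering O1, C2 (aryl), C3 (methyl), O4, C4a, C5 (OMe), C7 (allyl), C8a is used throughout. The given SMILES is read as the trans-(2R,3R) isomer.

**Step 1**
Reactants: 1 eugenol (4-allyl-2-methoxyphenol)
Product: 2 4-allyl-2-bromo-6-methoxyphenol (6-bromoeugenol)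
Conditions: NBS (1.0 equiv), iPr2NH (10 mol %), CH2Cl2, 0 °C, dark
Reagents that add atoms: N-bromosuccinimide, O=C1CCC(=O)N1Br
Why: Electrophilic aromatic bromination, in which the free OH is the strongest director and its para position is blocked by the allyl chain, so the amine-relayed bromine should go to the only open ortho carbon much faster than the unactivated terminal alkene can form a bromonium ion.

**Step 2**
Reactants: 2 4-allyl-2-bromo-6-methoxyphenol, 3 ethyl (S)-lactate
Product: 4 ethyl (2R)-2-(4-allyl-2-bromo-6-methoxyphenoxy)propanoate
Conditions: PPh3, DIAD, THF, 0 °C → rt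
Reagents that add atoms: none
Why: Mitsunobu etherification, in which the acidic bromophenol displaces the oxyphosphonium-activated lactate oxygen by SN2, so the S carbinol carbon is inverted to the R aryl ether that becomes C3.

**Step 3**
Reactants: 4 ethyl (2R)-2-(4-allyl-2-bromo-6-methoxyphenoxy)propanoate
Product: 5 (2R)-2-(4-allyl-2-bromo-6-methoxyphenoxy)-N-methoxy-N-methylpropanamide
Conditions: MeNH(OMe)·HCl, iPrMgCl, THF, −20 → 0 °C; sat. aq. NH4Cl
Reagents that add atoms: N,O-dimethylhydroxylamine hydrochloride, CNOC.Cl
Why: Weinreb amide formation by ester aminolysis with the chloromagnesium amide, which at low temperature should acylate faster than it removes the α-proton and does not exchange the electron-rich aryl bromide, so the R centre is kept.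

**Step 4**
Reactants: 6 4-bromo-2,6-dimethoxyphenol
Product: 7 5-bromo-1,3-dimethoxy-2-(methoxymethoxy)benzene
Conditions: MOMCl, K2CO3, acetone, 0 °C → rt
Reagents that add atoms: chloromethyl methyl ether, COCCl
Why: Williamson-type O-alkylation of the phenoxide with a very reactive chloromethyl ether gives an acetal that tolerates magnesium, hydride and hot carbonate.

**Step 5**
Reactants: 7 5-bromo-1,3-dimethoxy-2-(methoxymethoxy)benzene, 5 (2R)-2-(4-allyl-2-bromo-6-methoxyphenoxy)-N-methoxy-N-methylpropanamide
Product: 9 (2R)-2-(4-allyl-2-bromo-6-methoxyphenoxy)-1-[3,5-dimethoxy-4-(methoxymethoxy)phenyl]propan-1-one, via arylmagnesium bromide 8 (not isolated)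
Conditions: 7, Mg turnings, THF, 45 °C; then 5, THF, 0 °C; sat. aq. NH4Cl
Reagents that add atoms: magnesium, [Mg] (held in 8 only; 9 contains atoms of 5 and 7 alone)
Why: Grignard addition to a Weinreb amide, where the chelated tetrahedral magnesium adduct lasts until the quench, which stops over-addition and keeps the α-centre from enolising, and an arylmagnesium reagent does not undergo halogen–metal exchange with the aryl bromide of 5.

**Step 6**
Reactants: 9 (2R)-2-(4-allyl-2-bromo-6-methoxyphenoxy)-1-[3,5-dimethoxy-4-(methoxymethoxy)phenyl]propan-1-one
Product: 10 (1R,2R)-2-(4-allyl-2-bromo-6-methoxyphenoxy)-1-[3,5-dimethoxy-4-(methoxymethoxy)phenyl]propan-1-ol (threo)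
Conditions: LiBH(s-Bu)3 (L-Selectride), THF, −78 °C; sat. aq. NH4Cl
Reagents that add atoms: none
Why: Polar Felkin–Anh reduction, in which the C–OAr bond stands perpendicular to the carbonyl, the hindered and weakly basic aryloxy oxygen does not chelate, and the bulky hydride approaches anti to OAr past the small hydrogen, which should set C1 as R (syn, threo to the R centre already present).

**Step 7**
Reactants: 10 (1R,2R)-2-(4-allyl-2-bromo-6-methoxyphenoxy)-1-[3,5-dimethoxy-4-(methoxymethoxy)phenyl]propan-1-ol
Product: 11 (2R,3R)-7-allyl-2-[3,5-dimethoxy-4-(methoxymethoxy)phenyl]-5-methoxy-3-methyl-2,3-dihydro-1,4-benzodioxine (trans; MOM ether of the target)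
Conditions: CuI (10 mol %), 3,4,7,8-tetramethyl-1,10-phenanthroline (20 mol %), Cs2CO3 (2 equiv), toluene, 110 °C, Ar
Reagents that add atoms: none
Why: Cs2CO3 deprotonates the C1 hydroxyl at phenanthroline-ligated monovalent copper, the copper alkoxide adds oxidatively to the neighbouring C–Br bond to give a trivalent copper aryl alkoxide, and reductive elimination forms O1–C8a. The closest known reaction type is the ligand-accelerated Ullmann ether synthesis of secondary alcohols with aryl bromides, whose intramolecular form is an established entry to 1,4-benzodioxanes. The dioxane ring closes in a six-membered exo mode at an sp2 carbon (bromide leaves outside the new ring) by contraction of a seven-membered cupracycle made of Cu, O1, C2, C3, O4, C4a and C8a. No stereocentre is created, because only the O–H and C(sp2)–Br bonds break, so 1R,2R of 10 is carried over as 2R,3R (trans) and the benzylic carbon has no opportunity to ionise. The step needs chemoselectivity for C–O reductive elimination over β-hydride loss, intermolecular arylation and allyl-to-propenyl migration; the ortho tether holds the alkoxide beside the C–Br bond, the threo array lets aryl and methyl both sit equatorial in the closing ring, the phenol is masked as its MOM ether, and carbonate in toluene is far too weak a base for the benzylic–allylic CH2. Regiochemistry is not at stake, since O4 was fixed earlier on the OMe-flanked carbon and the bromine marks C8a.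

**Step 8**
Reactants: 11 (2R,3R)-7-allyl-2-[3,5-dimethoxy-4-(methoxymethoxy)phenyl]-5-methoxy-3-methyl-2,3-dihydro-1,4-benzodioxine
Product: 12 4-[(2R,3R)-7-allyl-5-methoxy-3-methyl-2,3-dihydro-1,4-benzodioxin-2-yl]-2,6-dimethoxyphenol (CNP0116579.1)
Conditions: NaHSO4·SiO2, CH2Cl2, rt; filtration
Reagents that add atoms: none
Why: Acid-catalysed acetal cleavage on a weakly acidic solid, where the acetal oxygen of the crowded aryl MOM ether is protonated far more readily than the aryl ether oxygen O1, and in a non-nucleophilic solvent any transient opening at C2 can only re-close to the more stable trans ring, so both stereocentres should be kept.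

**Compound list**
1 | eugenol (4-allyl-2-methoxyphenol) | C=CCc1ccc(O)c(OC)c1 | starting material
2 | 4-allyl-2-bromo-6-methoxyphenol | C=CCc1cc(Br)c(O)c(OC)c1 | intermediate
3 | ethyl (S)-lactate | C[C@H](O)C(=O)OCC | starting material
4 | ethyl (2R)-2-(4-allyl-2-bromo-6-methoxyphenoxy)propanoate | C[C@@H](Oc1c(Br)cc(CC=C)cc1OC)C(=O)OCC | intermediate
5 | (2R)-2-(4-allyl-2-bromo-6-methoxyphenoxy)-N-methoxy-N-methylpropanamide | C[C@@H](Oc1c(Br)cc(CC=C)cc1OC)C(=O)N(C)OC | intermediate
6 | 4-bromo-2,6-dimethoxyphenol | COc1cc(Br)cc(OC)c1O | starting material
7 | 5-bromo-1,3-dimethoxy-2-(methoxymethoxy)benzene | COCOc1c(OC)cc(Br)cc1OC | intermediate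
8 | [3,5-dimethoxy-4-(methoxymethoxy)phenyl]magnesium bromide (not isolated) | COCOc1c(OC)cc([Mg]Br)cc1OC | intermediate
9 | (2R)-2-(4-allyl-2-bromo-6-methoxyphenoxy)-1-[3,5-dimethoxy-4-(methoxymethoxy)phenyl]propan-1-one | C[C@@H](Oc1c(Br)cc(CC=C)cc1OC)C(=O)c1cc(OC)c(OCOC)c(OC)c1 | intermediate
10 | (1R,2R)-2-(4-allyl-2-bromo-6-methoxyphenoxy)-1-[3,5-dimethoxy-4-(methoxymethoxy)phenyl]propan-1-ol | O[C@H](c1cc(OC)c(OCOC)c(OC)c1)[C@@H](C)Oc1c(Br)cc(CC=C)cc1OC | intermediate
11 | (2R,3R)-7-allyl-2-[3,5-dimethoxy-4-(methoxymethoxy)phenyl]-5-methoxy-3-methyl-2,3-dihydro-1,4-benzodioxine | C=CCc1cc(OC)c2c(c1)O[C@H](c1cc(OC)c(OCOC)c(OC)c1)[C@@H](C)O2 | intermediate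
12 | 4-[(2R,3R)-7-allyl-5-methoxy-3-methyl-2,3-dihydro-1,4-benzodioxin-2-yl]-2,6-dimethoxyphenol | C=CCc1cc(OC)c2c(c1)O[C@H](c1cc(OC)c(O)c(OC)c1)[C@@H](C)O2 | target

**Step count**
Total step count: 8.
Longest linear sequence: 7 (steps 1, 2, 3, 5, 6, 7, 8, from eugenol).

**Steps most likely to fail**

Step 7. Oxidative addition of the electron-rich, ortho-oxygenated C–Br bond may be slow. That would leave time for three side processes:
- β-hydride loss from the copper alkoxide, which oxidises the alcohol and is coupled to hydrodebromination;
- migration of the allyl double bond into conjugation on long heating with carbonate;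
- expulsion of the aryloxide by the neighbouring alkoxide.

The fallback raises the reactivity of the electrophile and leaves the coupling temperature alone. It sets out from 10. A copper-catalysed aromatic Finkelstein exchange is run with CuI, NaI and trans-N,N'-dimethylcyclohexane-1,2-diamine in 1,4-dioxane at 110 °C. No base is present, so the alcohol stays untouched. This should give (1R,2R)-2-(4-allyl-2-iodo-6-methoxyphenoxy)-1-[3,5-dimethoxy-4-(methoxymethoxy)phenyl]propan-1-ol F1. The aryl iodide should then close with CuI, 1,10-phenanthroline and Cs2CO3 in toluene at about 80 °C, and the fallback comes back to the route at 11.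

Step 6. Facial selectivity may be poor if lithium bridges the carbonyl oxygen and the aryloxy or methoxy oxygens, because chelate-type delivery leads to the erythro alcohol.

The fallback replaces substrate control by catalyst control. It sets out from 9 and uses Noyori-type asymmetric transfer hydrogenation with RuCl(p-cymene)[(S,S)-TsDPEN] and HCO2H/Et3N 5:2 in EtOAc at rt.
- Hydride transfer is outer-sphere, so no chelate can form.
- The (S,S) catalyst attacks the face that gives (S)-1-phenylethanol from acetophenone. That face is the 1R carbinol here, because the α-oxygen reverses the CIP ranking of the two carbon substituents.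
- This sense is matched with the Felkin–Anh bias.
- The terminal alkene, aryl bromide and MOM group should be left alone.

The fallback comes back at 10 and makes no new compound (F0).

Step 8. Once the para oxygen is free, acid may ionise the C2–O1 bond. That would lead to epimerisation at C2 or to capture of the cation by a nucleophile.

The fallback removes the MOM group without any Brønsted acid. It sets out from 11. Et3SiOTf and 2,2'-bipyridyl in MeCN (0 °C → rt) exchange the aryl acetal directly for a silyl ether. This should give (2R,3R)-7-allyl-2-[3,5-dimethoxy-4-(triethylsilyloxy)phenyl]-5-methoxy-3-methyl-2,3-dihydro-1,4-benzodioxine F2. Bu4NF buffered with AcOH in THF at 0 °C then cleaves the silyl ether, and the fallback comes back at 12.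

**Further compounds**
F1 | step 7 | (1R,2R)-2-(4-allyl-2-iodo-6-methoxyphenoxy)-1-[3,5-dimethoxy-4-(methoxymethoxy)phenyl]propan-1-ol | O[C@H](c1cc(OC)c(OCOC)c(OC)c1)[C@@H](C)Oc1c(I)cc(CC=C)cc1OC
F0 | step 6 | none | none
F2 | step 8 | (2R,3R)-7-allyl-2-[3,5-dimethoxy-4-(triethylsilyloxy)phenyl]-5-methoxy-3-methyl-2,3-dihydro-1,4-benzodioxine | C=CCc1cc(OC)c2c(c1)O[C@H](c1cc(OC)c(O[Si](CC)(CC)CC)c(OC)c1)[C@@H](C)O2
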